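**Retrosynthetic overview**

1. Feature: in ring A the three oxygens (O1 at C8a, C5–OH, C7–OH) all lie ortho or para to the C4 carbonyl, so ring A is carried as a 2,4,6-trifluorophenyl ketone and each C–F bond is later exchanged for C–O by SNAr.
2. Target ⇐ MOM cleavage and fluoride unmasking ⇐ double SNAr with 2-(trimethylsilyl)ethoxide at C5 and C7 ⇐ 5,7-difluoro-3-(methoxymethoxy)isoflavanone.
3. That chromanone ⇐ O1–C8a bond by intramolecular SNAr of a primary alkoxide (ring C, the only ring made) ⇐ open-chain silyloxy trifluorophenyl ketone ⇐ C4–C4a bond from 2,4,6-trifluorophenyllithium and an α-quaternary aldehyde.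
4. C3 stereocentre ⇐ CuCl2–bis(oxazoline) monobenzoylation of the prochiral 2-aryl glycerol ⇐ C3–C1′ bond from the ring B aryllithium and bis-silylated dihydroxyacetone; ring B bromide ⇐ 1-bromo-2,4-dimethoxybenzene + prenyl bromide.
5. Ring order: rings A and B are bought as benzene rings; ring C is closed in step 11.

Key step: step 11

Abbreviations: Ar = 2,4-dimethoxy-3-(3-methylbut-2-en-1-yl)phenyl; TBS = tert-butyldimethylsilyl; MOM = methoxymethyl.

Assumption: 1,3-dihydroxyacetone is charged as its commercial dimer, which reacts as the monomer, and the (R,R)-ligand in step 4 is taken to acylate the arm that gives the (2R)-monobenzoate; if the sense of induction is the opposite, the (S,S)-ligand is used with no other change.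

**Route**

Step 1
Reactants: 1 1,3-dihydroxyacetone
Product: 2 1,3-bis[(tert-butyldimethylsilyl)oxy]propan-2-one
Conditions: TBSCl (2.2 equiv), imidazole, DMF, 0 °C → rt
Reagents that add atoms: tert-butyldimethylsilyl chloride, CC(C)(C)[Si](C)(C)Cl
Why: Silyl ether formation on both primary hydroxyls; the dimer cracks to the monomer under the conditions and the ketone is left free as the electrophile for step 3.

Step 2
Reactants: 3 1-bromo-2,4-dimethoxybenzene; 4 prenyl bromide (1-bromo-3-methylbut-2-ene)
Product: 6 1-bromo-2,4-dimethoxy-3-(3-methylbut-2-en-1-yl)benzene, via (3-bromo-2,6-dimethoxyphenyl)lithium 5 (not isolated)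
Conditions: lithium 2,2,6,6-tetramethylpiperidide (from 2,2,6,6-tetramethylpiperidine and n-BuLi), THF, −78 °C; then CuBr·SMe2 (10 mol %), 4, −78 → 0 °C
Reagents that add atoms: none
Why: Directed ortho-metalation at the C–H flanked by both methoxy groups (the most acidic site; the hindered amide base does not exchange the bromine), followed by copper-catalysed SN2 allylation at the primary carbon of prenyl bromide.

Step 3
Reactants: 6 1-bromo-2,4-dimethoxy-3-(3-methylbut-2-en-1-yl)benzene; 2 1,3-bis[(tert-butyldimethylsilyl)oxy]propan-2-one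
Product: 9 2-[2,4-dimethoxy-3-(3-methylbut-2-en-1-yl)phenyl]propane-1,2,3-triol, via [2,4-dimethoxy-3-(3-methylbut-2-en-1-yl)phenyl]lithium 7 (not isolated), via 2-aryl-1,3-bis(tert-butyldimethylsilyloxy)propan-2-ol 8 (not isolated)
Conditions: n-BuLi, THF, −78 °C; then 2, −78 → −20 °C; aqueous work-up; crude carbinol, Bu4NF, THF, rt
Reagents that add atoms: none
Why: Bromine–lithium exchange and 1,2-addition of the aryllithium to the ketone, then fluoride desilylation, should give the achiral triol with two enantiotopic CH2OH arms.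

Step 4
Reactants: 9 2-Ar-propane-1,2,3-triol
Product: 10 (2R)-2-Ar-2,3-dihydroxypropyl benzoate
Conditions: CuCl2 (10 mol %), (R,R)-2,2′-isopropylidenebis(4-phenyl-2-oxazoline) (10 mol %), BzCl (1.1 equiv), Et3N, THF, 0 °C → rt
Reagents that add atoms: benzoyl chloride, O=C(Cl)c1ccccc1
Why: Catalytic enantioselective desymmetrisation by monobenzoylation, in which the triol chelates the chiral CuCl2–bis(oxazoline) complex through the tertiary and one primary hydroxyl and the ligand directs benzoyl chloride to one enantiotopic primary hydroxyl, setting the fully substituted carbon that becomes C3.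

Step 5
Reactants: 10 (2R)-2-Ar-2,3-dihydroxypropyl benzoate
Product: 11 (2S)-3-[(tert-butyldimethylsilyl)oxy]-2-Ar-2-hydroxypropyl benzoate
Conditions: TBSCl, imidazole, CH2Cl2, 0 °C
Reagents that add atoms: tert-butyldimethylsilyl chloride, CC(C)(C)[Si](C)(C)Cl
Why: Selective silyl ether formation at the primary over the hindered tertiary hydroxyl, done cold and at once so that no 1,3-benzoyl shift between the two arms can erode the enantiomeric purity (the descriptor changes only through CIP priorities).

Step 6
Reactants: 11 (2S)-3-[(tert-butyldimethylsilyl)oxy]-2-Ar-2-hydroxypropyl benzoate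
Product: 12 (2S)-3-[(tert-butyldimethylsilyl)oxy]-2-Ar-2-(methoxymethoxy)propyl benzoate
Conditions: MOMCl (6 equiv), i-Pr2NEt (8 equiv), Bu4NI (0.2 equiv), ClCH2CH2Cl, 50 °C
Reagents that add atoms: chloromethyl methyl ether, COCCl
Why: O-alkylation of the tertiary alcohol to the MOM acetal under amine-base conditions with iodide catalysis, which avoids a free alkoxide and hence benzoyl or silyl migration.

Step 7
Reactants: 12 (2S)-3-[(tert-butyldimethylsilyl)oxy]-2-Ar-2-(methoxymethoxy)propyl benzoate
Product: 13 (2S)-3-[(tert-butyldimethylsilyl)oxy]-2-Ar-2-(methoxymethoxy)propan-1-ol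
Conditions: i-Bu2AlH (3 equiv), CH2Cl2, −78 → −40 °C; aqueous potassium sodium tartrate
Reagents that add atoms: none
Why: Reductive cleavage of the benzoate ester at low temperature releases the primary alcohol without a basic alkoxide at room temperature, so the 1,3-silyl shift that would interchange the two arms (racemisation) is avoided.

Step 8
Reactants: 13 (2S)-3-[(tert-butyldimethylsilyl)oxy]-2-Ar-2-(methoxymethoxy)propan-1-ol
Product: 14 (2R)-3-[(tert-butyldimethylsilyl)oxy]-2-Ar-2-(methoxymethoxy)propanal
Conditions: Dess–Martin periodinane, pyridine, CH2Cl2, 0 °C → rt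
Reagents that add atoms: none
Why: Dess–Martin oxidation of the primary alcohol; the aldehyde has no α-hydrogen, so the stereocentre is secure, and the prenyl alkene is inert to the reagent.

Step 9
Reactants: 15 1,3,5-trifluorobenzene; 14 (2R)-3-[(tert-butyldimethylsilyl)oxy]-2-Ar-2-(methoxymethoxy)propanal
Product: 17 (2R)-3-[(tert-butyldimethylsilyl)oxy]-2-Ar-2-(methoxymethoxy)-1-(2,4,6-trifluorophenyl)propan-1-ol (both C1 epimers), via (2,4,6-trifluorophenyl)lithium 16 (not isolated)
Conditions: 15, n-BuLi, THF, −78 °C; then 14, −78 °C; H2O quench at −78 °C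
Reagents that add atoms: none
Why: Lithiation of 1,3,5-trifluorobenzene between two fluorines and 1,2-addition of the aryllithium to the aldehyde, held at −78 °C so that the aryllithium does not lose LiF to an aryne; the carbinol configuration is irrelevant because it is oxidised next.

Step 10
Reactants: 17 (2R)-3-[(tert-butyldimethylsilyl)oxy]-2-Ar-2-(methoxymethoxy)-1-(2,4,6-trifluorophenyl)propan-1-ol
Product: 18 (2R)-3-[(tert-butyldimethylsilyl)oxy]-2-Ar-2-(methoxymethoxy)-1-(2,4,6-trifluorophenyl)propan-1-one
Conditions: Dess–Martin periodinane, pyridine, CH2Cl2, rt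
Reagents that add atoms: none
Why: Dess–Martin oxidation of the secondary benzylic carbinol to the non-enolisable aryl ketone, merging both epimers into the cyclisation precursor.

Step 11
Reactants: 18 (2R)-3-[(tert-butyldimethylsilyl)oxy]-2-Ar-2-(methoxymethoxy)-1-(2,4,6-trifluorophenyl)propan-1-one
Product: 20 (3R)-3-Ar-5,7-difluoro-3-(methoxymethoxy)-2,3-dihydro-4H-chromen-4-one, via tetrabutylammonium primary alkoxide 19 (not isolated)
Conditions: Bu4NF (1.2 equiv), THF (0.02 M), 0 °C → rt
Reagents that add atoms: none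
Why: Fluoride cleaves the primary O–Si bond and the resulting tetrabutylammonium alkoxide 19 adds to one ortho C–F carbon of the 2,4,6-trifluorophenyl ketone, the anionic σ-adduct being stabilised by the ortho carbonyl and the two remaining fluorines before it expels fluoride (addition–elimination, SNAr). The closest known reaction type is the base-induced cyclisation of 1-(2-fluoroaryl)-3-hydroxypropan-1-ones to chroman-4-ones. Ring C closes in a 6-exo-trig mode through the new O1–C8a bond. No stereocentre is created, and C3, which is fully substituted and cannot enolise, keeps the configuration fixed in step 4. The step needs chemoselectivity for closure through the primary oxygen: the tertiary oxygen is blocked as its MOM ether so that no 5-exo closure to a benzofuran-3-one can occur, and the irreversible attack on the highly electrophilic trifluorinated ring at 0 °C should outrun retro-aldol loss of formaldehyde from 19. No regiochemical question arises because the two ortho fluorines of the symmetric ring A precursor are equivalent and the para fluorine is out of reach.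

Step 12
Reactants: 20 (3R)-3-Ar-5,7-difluoro-3-(methoxymethoxy)-2,3-dihydro-4H-chromen-4-one
Product: 21 (3R)-3-Ar-3-(methoxymethoxy)-5,7-bis[2-(trimethylsilyl)ethoxy]-2,3-dihydro-4H-chromen-4-one
Conditions: Me3SiCH2CH2OH (5 equiv), NaH (4.5 equiv), DMF, 0 °C; then 20, 0 → 50 °C
Reagents that add atoms: 2-(trimethylsilyl)ethanol, C[Si](C)(C)CCO
Why: Two successive SNAr displacements of the fluorides ortho (C5) and para (C7) to the C4 carbonyl by sodium 2-(trimethylsilyl)ethoxide; the first ether stays neutral and so does not shut down the second substitution as a phenoxide would, and C3, having no α-hydrogen, cannot epimerise or trigger ring opening under the base.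

Step 13
Reactants: 21 (3R)-3-Ar-3-(methoxymethoxy)-5,7-bis[2-(trimethylsilyl)ethoxy]-2,3-dihydro-4H-chromen-4-one
Product: 22 (3R)-3-Ar-5,7-dihydroxy-3-(methoxymethoxy)-2,3-dihydro-4H-chromen-4-one
Conditions: Bu4NF (4 equiv), THF, rt → 50 °C; pH 6 buffer work-up
Reagents that add atoms: none
Why: Fluoride-induced β-elimination of the two 2-(trimethylsilyl)ethyl aryl ethers releases ethene, Me3SiF and the carbonyl-stabilised phenoxides, while the MOM acetal keeps the C3 oxygen masked against base-induced α-ketol rearrangement.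

Step 14
Reactants: 22 (3R)-3-Ar-5,7-dihydroxy-3-(methoxymethoxy)-2,3-dihydro-4H-chromen-4-one
Product: 23 (3R)-3,5,7-trihydroxy-3-[2,4-dimethoxy-3-(3-methylbut-2-en-1-yl)phenyl]-2,3-dihydro-4H-chromen-4-one
Conditions: ZnBr2 (1 equiv), n-PrSH (2 equiv), CH2Cl2, 0 °C
Reagents that add atoms: none
Why: Lewis acid–thiol cleavage of the MOM acetal, in which the thiol captures the methoxymethyl unit so that neither the prenyl alkene nor the nucleophilic ring A sees a protic acid or a free formaldehyde equivalent, and the α-keto position of C3 disfavours ionisation of the C3–O bond.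

**Compound list**

1 | 1,3-dihydroxyacetone (charged as its dimer) | OCC(=O)CO | starting material
2 | 1,3-bis[(tert-butyldimethylsilyl)oxy]propan-2-one | CC(C)(C)[Si](C)(C)OCC(=O)CO[Si](C)(C)C(C)(C)C | intermediate
3 | 1-bromo-2,4-dimethoxybenzene | COc1ccc(Br)c(OC)c1 | starting material
4 | prenyl bromide (1-bromo-3-methylbut-2-ene) | CC(C)=CCBr | starting material
5 | (3-bromo-2,6-dimethoxyphenyl)lithium | COc1ccc(Br)c(OC)c1[Li] | intermediate
6 | 1-bromo-2,4-dimethoxy-3-(3-methylbut-2-en-1-yl)benzene | COc1ccc(Br)c(OC)c1CC=C(C)C | intermediate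
7 | [2,4-dimethoxy-3-(3-methylbut-2-en-1-yl)phenyl]lithium | [Li]c1ccc(OC)c(CC=C(C)C)c1OC | intermediate
8 | 2-Ar-1,3-bis[(tert-butyldimethylsilyl)oxy]propan-2-ol | CC(C)(C)[Si](C)(C)OCC(O)(CO[Si](C)(C)C(C)(C)C)c1ccc(OC)c(CC=C(C)C)c1OC | intermediate
9 | 2-Ar-propane-1,2,3-triol | OCC(O)(CO)c1ccc(OC)c(CC=C(C)C)c1OC | intermediate
10 | (2R)-2-Ar-2,3-dihydroxypropyl benzoate | O=C(OC[C@](O)(CO)c1ccc(OC)c(CC=C(C)C)c1OC)c1ccccc1 | intermediate
11 | (2S)-3-[(tert-butyldimethylsilyl)oxy]-2-Ar-2-hydroxypropyl benzoate | O=C(OC[C@](O)(CO[Si](C)(C)C(C)(C)C)c1ccc(OC)c(CC=C(C)C)c1OC)c1ccccc1 | intermediate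
12 | (2S)-3-[(tert-butyldimethylsilyl)oxy]-2-Ar-2-(methoxymethoxy)propyl benzoate | O=C(OC[C@](OCOC)(CO[Si](C)(C)C(C)(C)C)c1ccc(OC)c(CC=C(C)C)c1OC)c1ccccc1 | intermediate
13 | (2S)-3-[(tert-butyldimethylsilyl)oxy]-2-Ar-2-(methoxymethoxy)propan-1-ol | OC[C@](OCOC)(CO[Si](C)(C)C(C)(C)C)c1ccc(OC)c(CC=C(C)C)c1OC | intermediate
14 | (2R)-3-[(tert-butyldimethylsilyl)oxy]-2-Ar-2-(methoxymethoxy)propanal | O=C[C@](OCOC)(CO[Si](C)(C)C(C)(C)C)c1ccc(OC)c(CC=C(C)C)c1OC | intermediate
15 | 1,3,5-trifluorobenzene | Fc1cc(F)cc(F)c1 | starting material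
16 | (2,4,6-trifluorophenyl)lithium | [Li]c1c(F)cc(F)cc1F | intermediate
17 | (2R)-3-[(tert-butyldimethylsilyl)oxy]-2-Ar-2-(methoxymethoxy)-1-(2,4,6-trifluorophenyl)propan-1-ol, both C1 epimers | OC(c1c(F)cc(F)cc1F)[C@](OCOC)(CO[Si](C)(C)C(C)(C)C)c1ccc(OC)c(CC=C(C)C)c1OC | intermediate
18 | (2R)-3-[(tert-butyldimethylsilyl)oxy]-2-Ar-2-(methoxymethoxy)-1-(2,4,6-trifluorophenyl)propan-1-one | O=C(c1c(F)cc(F)cc1F)[C@](OCOC)(CO[Si](C)(C)C(C)(C)C)c1ccc(OC)c(CC=C(C)C)c1OC | intermediate
19 | tetrabutylammonium (2R)-2-Ar-2-(methoxymethoxy)-3-oxo-3-(2,4,6-trifluorophenyl)propan-1-olate | O=C(c1c(F)cc(F)cc1F)[C@](OCOC)(C[O-])c1ccc(OC)c(CC=C(C)C)c1OC.CCCC[N+](CCCC)(CCCC)CCCC | intermediate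
20 | (3R)-3-Ar-5,7-difluoro-3-(methoxymethoxy)-2,3-dihydro-4H-chromen-4-one | COc1ccc([C@@]2(OCOC)COc3cc(F)cc(F)c3C2=O)c(OC)c1CC=C(C)C | intermediate
21 | (3R)-3-Ar-3-(methoxymethoxy)-5,7-bis[2-(trimethylsilyl)ethoxy]-2,3-dihydro-4H-chromen-4-one | COc1ccc([C@@]2(OCOC)COc3cc(OCC[Si](C)(C)C)cc(OCC[Si](C)(C)C)c3C2=O)c(OC)c1CC=C(C)C | intermediate
22 | (3R)-3-Ar-5,7-dihydroxy-3-(methoxymethoxy)-2,3-dihydro-4H-chromen-4-one | COc1ccc([C@@]2(OCOC)COc3cc(O)cc(O)c3C2=O)c(OC)c1CC=C(C)C | intermediate
23 | (3R)-3,5,7-trihydroxy-3-[2,4-dimethoxy-3-(3-methylbut-2-en-1-yl)phenyl]-2,3-dihydro-4H-chromen-4-one | COc1ccc([C@@]2(O)COc3cc(O)cc(O)c3C2=O)c(OC)c1CC=C(C)C | target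

**Step count**

Total steps: 14. Longest linear sequence: 13 steps (steps 2–14 from 3 and 4; the branch from 1 joins at step 3 and is equally long).

**Steps most likely to fail**

Step 11. Once the silyl ether is cleaved, the free β-alkoxy ketone may lose formaldehyde by retro-aldol fragmentation (and re-add it without facial control) faster than the alkoxide closes ring C, or adventitious hydroxide may cleave the aryl ketone. Either process would destroy or racemise C3. The fallback closes the same O1–C8a bond one oxidation level lower, where no retro-aldol is possible. It sets out from 17: Bu4NF in THF at 0 °C should give (2R)-2-Ar-2-(methoxymethoxy)-1-(2,4,6-trifluorophenyl)propane-1,3-diol F1. KOt-Bu (1.1 equiv) in THF at 0 → 50 °C should then effect intramolecular SNAr of the primary alkoxide on the polyfluorinated ring (only this oxygen can reach an ortho carbon through a six-membered ring), giving (3R)-3-Ar-5,7-difluoro-3-(methoxymethoxy)chroman-4-ol F2. Dess–Martin oxidation of F2 returns to the route at 20.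

Step 12. The second displacement may stall because the ring carrying one new alkoxy group is less electrophilic, while on heating the silylethoxide decomposes by Peterson-type loss of ethene to silanolate, which would convert the substrate to an unreactive phenoxide. The fallback uses a thermally robust oxygen nucleophile and a different unmasking. It sets out from 20: allyl alcohol and NaH in DMF at up to 90 °C should give (3R)-3-Ar-5,7-bis(allyloxy)-3-(methoxymethoxy)-2,3-dihydro-4H-chromen-4-one F3. Deallylation with Pd(PPh3)4 (zerovalent palladium, catalytic) and morpholine in THF at rt leaves the prenyl group and the MOM ether untouched and returns to the route at 22.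

Step 4. The ortho-methoxy group of ring B may compete for copper and the electron-rich, hindered aryl carbinol may bind differently from simpler 2-aryl glycerols, leading to poor discrimination of the two arms, over-benzoylation, or erosion by 1,3-benzoyl shift. The fallback replaces asymmetric catalysis by resolution with recycling. It sets out from 9: BzCl (1.0 equiv) and 2,4,6-collidine in CH2Cl2 at −40 °C should give racemic 2-Ar-2,3-dihydroxypropyl benzoate F4. Preparative chromatography on an amylose tris(3,5-dimethylphenylcarbamate) phase separates 10, at which the route is rejoined, from (2S)-2-Ar-2,3-dihydroxypropyl benzoate F5. F5 is returned to the achiral triol 9 by K2CO3 in MeOH and recycled.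

**Further compounds**

F1 | step 11 | (2R)-2-Ar-2-(methoxymethoxy)-1-(2,4,6-trifluorophenyl)propane-1,3-diol, both C1 epimers | OC(c1c(F)cc(F)cc1F)[C@](OCOC)(CO)c1ccc(OC)c(CC=C(C)C)c1OC
F2 | step 11 | (3R)-3-Ar-5,7-difluoro-3-(methoxymethoxy)chroman-4-ol, both C4 epimers | COc1ccc([C@@]2(OCOC)COc3cc(F)cc(F)c3C2O)c(OC)c1CC=C(C)C
F3 | step 12 | (3R)-3-Ar-5,7-bis(allyloxy)-3-(methoxymethoxy)-2,3-dihydro-4H-chromen-4-one | COc1ccc([C@@]2(OCOC)COc3cc(OCC=C)cc(OCC=C)c3C2=O)c(OC)c1CC=C(C)C
F4 | step 4 | racemic 2-Ar-2,3-dihydroxypropyl benzoate | O=C(OCC(O)(CO)c1ccc(OC)c(CC=C(C)C)c1OC)c1ccccc1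
F5 | step 4 | (2S)-2-Ar-2,3-dihydroxypropyl benzoate | O=C(OC[C@@](O)(CO)c1ccc(OC)c(CC=C(C)C)c1OC)c1ccccc1
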